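The data stem from a simulated flask on assumed constants, noise included.

- Amounts of starting complex and leaving ligand are the same in the flasks below; the amount of incoming ligand differs.

| setting | ash | birch | Saturday's | Tuesday's | Wednesday's |
|---|---|---|---|---|---|
| starting complex | 0.49 M | 0.49 M | 0.49 M | 0.49 M | 0.49 M |
| incoming ligand | 0.22 M | 1.6 M | 1.96 M | 0.392 M | 0.735 M |
| leaving ligand | 0.49 M | 0.49 M | 0.490 M | 0.490 M | 0.490 M |
| remark | run made earlier | run made earlier |  |  |  |
| time |  |  | 50 min | 50 min | 50 min |

| run | time / min | complex with one exchanged / % | complex with two exchanged / % |
|---|---|---|---|
| ash | 1.50 | 6.6 | 0.4 |
| ash | 5.00 | 13.1 | 0 |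
| ash | 8.00 | 19.3 | 2.6 |
| ash | 15.0 | 21.6 | 3.0 |
| ash | 20.0 | 24.2 | 3.1 |
| ash | 25.0 | 24.9 | 5.5 |
| birch | 1.50 | 29.2 | 6.3 |
| birch | 5.00 | 39.8 | 26.2 |
| birch | 8.00 | 33.5 | 41.2 |
| birch | 15.0 | 19.1 | 56.1 |
| birch | 20.0 | 12.7 | 61.9 |
| birch | 25.0 | 7.9 | 67.0 |

(each reading ± 1 percentage point)

1. which of these holds the largest part of the starting complex at the end of Saturday's (complex with two exchanged / complex with one exchanged / starting complex)
2. which of these holds the largest part of the starting complex at the end of Tuesday's (complex with two exchanged / complex with one exchanged / starting complex)
3. which of these holds the largest part of the starting complex at the end of Wednesday's (complex with two exchanged / complex with one exchanged / starting complex)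
4. how much complex with one exchanged is there at the end of Wednesday's, in percent of the starting complex charged



- Both exchanges take the same incoming ligand, so c(incoming ligand) and time drop out of the ratio of their rates. What stays is how readily a molecule of complex with one exchanged takes ligand compared with a molecule of starting complex.
- Where complex with one exchanged tops out, it is made as fast as it is used, so that ratio equals c(starting complex)/c(complex with one exchanged). Birch reads highest at 5.00 min, with 39.8% of it and 26.2% of complex with two exchanged. I count the unseen 34.0% as starting complex, and that reads s = 0.854, the selectivity factor.
- This gives the path of a flask, not the moment it stands anywhere on that path. If a fraction x of the starting complex remains, complex with one exchanged is x to the power s, minus x, divided by the gap between s and one.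
- Try x = 0.100, which gives 27.4%. That state costs 1.53 equivalents of incoming ligand, and Wednesday's is charged with 1.50, so I take this state for its end on one assumption that the path can't test: that its charge of ligand is about used up by then. My number is 27.4%.
- The weak link is that unseen amount, because birch still has 25.1% unseen at 25.0 min. So I read s again at 1.50 min: complex with two exchanged over complex with one exchanged, doubled, over the natural log of the fraction consumed, gives 0.984, within the scatter. Wednesday's then gives 23.5%, so I expect 23.5% to 27.4%.
- The forecast, holding that “about a quarter of the starting complex behaves as inert”, names complex with two exchanged for Saturday's, complex with one exchanged for Tuesday's and complex with two exchanged for Wednesday's. Its number is 28%, within 21% to 34%, close to mine by another route.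
- The flasks end with complex with two exchanged for Saturday's, complex with one exchanged for Tuesday's and complex with two exchanged for Wednesday's, and with 23.8% of complex with one exchanged in Wednesday's, so the forecast held. My assumption did not: Wednesday's still has 12% of its incoming ligand at the end.

    complex with two exchanged ⇌ isomer of the product (K = 0.310, k = 0.00120 /s)
    2 starting complex → homo dimer (k = 6.70 × 10⁻⁴ /M/s)
    complex with one exchanged + incoming ligand → leaving ligand + complex with two exchanged (k = 0.00250 /M/s)
    starting complex + incoming ligand → leaving ligand + complex with one exchanged (k = 0.00320 /M/s)

- At 50.0 min in Wednesday's, the first exchange uses incoming ligand at 0.34 of the rate of the second, so complex with one exchanged is being used faster than it is made, and c(starting complex)/c(complex with one exchanged) divided by s gives 0.311 for that moment. In Tuesday's the same quotient at 25.0 min is 0.953, near the balance, and complex with one exchanged goes from 32.6% there to 31.8% at 50.0 min.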